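**Retrosynthetic overview**

1. The target comes from its 7,4'-bis(silyl ether) 11. The 1,1-dimethylallyl group at C6 comes from an aromatic Claisen rearrangement of a 5-O-prenyl ether (9 → 11); until then the prenyl ether protects the 5-OH.
2. The pyranone (O1, C2, C3, C4, C4a, C8a) is not closed directly. It arises by contraction of the seven-membered ring of the 1,3-benzodioxepin-5-one 7, in which the oxygen of the later 3-OH is a ring member between C2 and C3. This 1,2-shift of C2 from oxygen to carbon makes the C2–C3 bond and both stereocentres.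
3. Enabling feature: C2 bears the ring oxygen O1 and a 4-oxygenated aryl group, so it ionises easily to an oxocarbenium ion. C3 bears a hydroxyl next to the C4 ketone, an enolisable α-hydroxy ketone. The C3 oxygen can therefore be tied to C2 as a mixed acetal and released again as the 3-OH.
4. Acetal 7 is made from hydroxy ketone 5 and aldehyde 6. Compound 5 comes from 2,4,6-trihydroxyacetophenone by 4-O-silylation, mono-O-prenylation and enolate hydroxylation.
5. Ring order: both benzene rings are bought, the seven-membered acetal ring is closed in step 4, and the pyranone is formed from it in step 5.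

Key step: step 5

Assumption: the sense of induction of the chiral acid in step 5 cannot be derived from a model with confidence; the catalyst enantiomer that gives the (2R,3R) series is the one to be used.

**Route**

Step 1
Reactants: 1 2,4,6-trihydroxyacetophenone
Product: 2 1-[4-(tert-butyldimethylsilyloxy)-2,6-dihydroxyphenyl]ethan-1-one
Conditions: TBSCl (1.05 equiv), imidazole (1.1 equiv), DMF, 0 °C
Reagents that add atoms: tert-butyldimethylsilyl chloride, CC(C)(C)[Si](C)(C)Cl
Why: The 4-OH is the only hydroxyl of 1 that is not hydrogen-bonded to the ketone and is the most acidic one, so silyl ether formation with one equivalent should take place there.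

Step 2
Reactants: 2 1-[4-(tert-butyldimethylsilyloxy)-2,6-dihydroxyphenyl]ethan-1-one; 3 3-methylbut-2-en-1-ol
Product: 4 1-[4-(tert-butyldimethylsilyloxy)-2-hydroxy-6-(3-methylbut-2-enyloxy)phenyl]ethan-1-one
Conditions: PPh3, DIAD (1.05 equiv each), THF, 0 °C → rt
Reagents that add atoms: none
Why: Mitsunobu etherification of one of the two equivalent chelated phenols with the primary allylic alcohol (SN2 at the primary carbon) should stop at the mono-ether, because the remaining hydroxyl is then fully locked in the hydrogen bond to the ketone.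

Step 3
Reactants: 4 1-[4-(tert-butyldimethylsilyloxy)-2-hydroxy-6-(3-methylbut-2-enyloxy)phenyl]ethan-1-one
Product: 5 1-[4-(tert-butyldimethylsilyloxy)-2-hydroxy-6-(3-methylbut-2-enyloxy)phenyl]-2-hydroxyethan-1-one
Conditions: KHMDS (2.2 equiv), THF, −78 °C; 2-(phenylsulfonyl)-3-phenyloxaziridine (1.1 equiv), −78 °C; AcOH (2.2 equiv)
Reagents that add atoms: 2-(phenylsulfonyl)-3-phenyloxaziridine, O=S(=O)(c1ccccc1)N1OC1c1ccccc1
Why: Enolate hydroxylation of the potassium enolate of the methyl ketone (formed beside the phenoxide) with the N-sulfonyloxaziridine should give the primary α-hydroxy ketone, while the electron-rich prenyl alkene, which an epoxidising oxidant would attack, is left alone.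

Step 4
Reactants: 5 1-[4-(tert-butyldimethylsilyloxy)-2-hydroxy-6-(3-methylbut-2-enyloxy)phenyl]-2-hydroxyethan-1-one; 6 4-(tert-butyldimethylsilyloxy)benzaldehyde
Product: 7 8-(tert-butyldimethylsilyloxy)-2-[4-(tert-butyldimethylsilyloxy)phenyl]-6-(3-methylbut-2-enyloxy)-4H-1,3-benzodioxepin-5-one (racemic at the acetal carbon)
Conditions: PPTS (10 mol%), 4 Å MS, CH2Cl2, 40 °C
Reagents that add atoms: none
Why: Acid-catalysed acetalisation of the aldehyde with the primary hydroxyl and the phenol, with water taken up by the molecular sieves, should give the seven-membered mixed aryl alkyl acetal, helped by the electron-rich aryl group that stabilises the intermediate oxocarbenium ion.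

Step 5
Reactants: 7 8-(tert-butyldimethylsilyloxy)-2-[4-(tert-butyldimethylsilyloxy)phenyl]-6-(3-methylbut-2-enyloxy)-4H-1,3-benzodioxepin-5-one
Product: 9 (2R,3R)-7-(tert-butyldimethylsilyloxy)-2-[4-(tert-butyldimethylsilyloxy)phenyl]-3-hydroxy-5-(3-methylbut-2-enyloxy)chroman-4-one, via oxocarbenium–enediol ion pair 8 (not isolated)
Conditions: TRIP [3,3'-bis(2,4,6-triisopropylphenyl)-1,1'-binaphthyl-2,2'-diyl hydrogen phosphate] (10 mol%, the enantiomer that delivers the (2R,3R) series), 5 Å MS, toluene (0.02 M), 40 °C
Reagents that add atoms: none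
Why: Proposed new method: the chiral phosphoric acid protonates the acetal oxygen O3 of the seven-membered ring and the C2–O3 bond breaks, since the cation at C2 is stabilised by the lone pair of O1 and by the 4-silyloxyphenyl group; in the resulting ion pair 8 the freed 2-hydroxy ketone is enolised by the phosphate from its internally hydrogen-bonded s-cis conformer to the cis-enediol. The enediol carbon (future C3) then adds to the oxocarbenium carbon (future C2) in a 6-(enolendo)-endo-trig closure that forms the C2–C3 bond and the pyranone, so that C2 has moved from O3 to the neighbouring carbon (1,2-shift from O to C), O3 has become the exocyclic 3-OH and the seven-membered ring has contracted to the six-membered one. The closest known reaction types are the Petasis–Ferrier rearrangement of cyclic vinyl acetals (oxocarbenium–enolate ion pair that recombines at carbon), chiral phosphoric acid-catalysed enantioselective rearrangements of this type (aza-Petasis–Ferrier and related O-to-C shifts of cyclic vinyl acetals), and the addition of titanium enolates of α-oxygenated ketones to acetals; new here is that the enol is formed only after ionisation and that the acetal oxygen sits on the nucleophilic carbon itself. Both stereocentres arise in the one C–C bond formation between two planar centres that are held on the chiral phosphate by O–H···O hydrogen bonds, so that the absolute configuration is set by the catalyst and the racemic acetal centre of 7 is erased on ionisation (stereoconvergent). The 2,3-trans relation should follow from a half-chair transition state in which the (E)-oxocarbenium ion holds the aryl group pseudo-equatorial and the cis-enediol holds the C3 oxygen pseudo-equatorial. The step needs attack of the unsubstituted enediol carbon (six-membered aryl ketone) and not of the aryl-bearing one (five-membered hydroxy aldehyde), carbon and not oxygen recombination, and no arene alkylation: the first is favoured by the lower substitution of that carbon and the conjugated hydroxycarbenium ion it leaves, re-closure at oxygen or ionisation of the C2–O1 bond only returns 7, and the acyl group on the A ring and high dilution hold back Friedel–Crafts attack.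

Step 6
Reactants: 9 (2R,3R)-7-(tert-butyldimethylsilyloxy)-2-[4-(tert-butyldimethylsilyloxy)phenyl]-3-hydroxy-5-(3-methylbut-2-enyloxy)chroman-4-one
Product: 11 (2R,3R)-7-(tert-butyldimethylsilyloxy)-2-[4-(tert-butyldimethylsilyloxy)phenyl]-3,5-dihydroxy-6-(2-methylbut-3-en-2-yl)chroman-4-one, via ortho-dienone 10 (not isolated)
Conditions: Eu(fod)3 (10 mol%), CHCl3, 60 °C
Reagents that add atoms: none
Why: The europium(III)-catalysed aromatic Claisen rearrangement ([3,3]) of the 5-O-prenyl ether, activated by chelation of Eu between the C4 carbonyl and the ether oxygen, can deliver the allyl unit with inversion only to the single free ortho position C6, and dienone 10 then enolises to the chelated 5-OH phenol without touching the two stereocentres.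

Step 7
Reactants: 11 (2R,3R)-7-(tert-butyldimethylsilyloxy)-2-[4-(tert-butyldimethylsilyloxy)phenyl]-3,5-dihydroxy-6-(2-methylbut-3-en-2-yl)chroman-4-one
Product: 12 (2R,3R)-3,5,7-trihydroxy-2-(4-hydroxyphenyl)-6-(2-methylbut-3-en-2-yl)chroman-4-one (target)
Conditions: HF·pyridine, pyridine, THF, 0 °C → rt
Reagents that add atoms: none
Why: Fluoride-mediated desilylation of the two aryl silyl ethers under buffered conditions should be neither basic enough to open or epimerise the dihydroflavonol nor acidic enough to add the ortho hydroxyls to the 1,1-dimethylallyl group.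

**Compound list**

1 | 2,4,6-trihydroxyacetophenone | CC(=O)c1c(O)cc(O)cc1O | starting material
2 | 1-[4-(tert-butyldimethylsilyloxy)-2,6-dihydroxyphenyl]ethan-1-one | CC(=O)c1c(O)cc(O[Si](C)(C)C(C)(C)C)cc1O | intermediate
3 | 3-methylbut-2-en-1-ol | CC(C)=CCO | starting material
4 | 1-[4-(tert-butyldimethylsilyloxy)-2-hydroxy-6-(3-methylbut-2-enyloxy)phenyl]ethan-1-one | CC(=O)c1c(O)cc(O[Si](C)(C)C(C)(C)C)cc1OCC=C(C)C | intermediate
5 | 1-[4-(tert-butyldimethylsilyloxy)-2-hydroxy-6-(3-methylbut-2-enyloxy)phenyl]-2-hydroxyethan-1-one | OCC(=O)c1c(O)cc(O[Si](C)(C)C(C)(C)C)cc1OCC=C(C)C | intermediate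
6 | 4-(tert-butyldimethylsilyloxy)benzaldehyde | O=Cc1ccc(O[Si](C)(C)C(C)(C)C)cc1 | starting material
7 | 8-(tert-butyldimethylsilyloxy)-2-[4-(tert-butyldimethylsilyloxy)phenyl]-6-(3-methylbut-2-enyloxy)-4H-1,3-benzodioxepin-5-one (racemic) | O=C1COC(c2ccc(O[Si](C)(C)C(C)(C)C)cc2)Oc2cc(O[Si](C)(C)C(C)(C)C)cc(OCC=C(C)C)c21 | intermediate
8 | ring-opened ion pair: O-aryl oxocarbenium ion at the later C2 beside the cis-enediol of the 2-hydroxy ketone (cation shown; the counter-ion is the phosphate of the catalyst) | O/C=C(\O)c1c(OCC=C(C)C)cc(O[Si](C)(C)C(C)(C)C)cc1/[O+]=C/c1ccc(O[Si](C)(C)C(C)(C)C)cc1 | intermediate (not isolated)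
9 | (2R,3R)-7-(tert-butyldimethylsilyloxy)-2-[4-(tert-butyldimethylsilyloxy)phenyl]-3-hydroxy-5-(3-methylbut-2-enyloxy)chroman-4-one | CC(C)=CCOc1cc(O[Si](C)(C)C(C)(C)C)cc2c1C(=O)[C@H](O)[C@@H](c1ccc(O[Si](C)(C)C(C)(C)C)cc1)O2 | intermediate
10 | ortho-dienone: 6-(2-methylbut-3-en-2-yl)-6H-chromane-4,5-dione tautomer of 11 (C6 epimers) | C=CC(C)(C)C1C(O[Si](C)(C)C(C)(C)C)=CC2=C(C1=O)C(=O)[C@H](O)[C@@H](c1ccc(O[Si](C)(C)C(C)(C)C)cc1)O2 | intermediate (not isolated)
11 | (2R,3R)-7-(tert-butyldimethylsilyloxy)-2-[4-(tert-butyldimethylsilyloxy)phenyl]-3,5-dihydroxy-6-(2-methylbut-3-en-2-yl)chroman-4-one | C=CC(C)(C)c1c(O[Si](C)(C)C(C)(C)C)cc2c(c1O)C(=O)[C@H](O)[C@@H](c1ccc(O[Si](C)(C)C(C)(C)C)cc1)O2 | intermediate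
12 | (2R,3R)-3,5,7-trihydroxy-2-(4-hydroxyphenyl)-6-(2-methylbut-3-en-2-yl)chroman-4-one | C=CC(C)(C)c1c(O)cc2c(c1O)C(=O)[C@H](O)[C@@H](c1ccc(O)cc1)O2 | target

**Step count and risks**

Total step count: 7. Longest linear sequence: 7 steps (from 1).

Steps most likely to fail:

Step 5 (proposed new method). Three things may go wrong: the weak acid may ionise the acetal but fail to enolise the ring-opened hydroxy ketone, so that 7 only racemises; the facial discrimination in the ion pair may be low; or the closure may run through the diastereomeric transition state to the 2,3-cis series. The fallback uses known chemistry, gives up the ring contraction, sets out from 5 and 6 and comes back at 9. A direct syn-selective aldol addition of the α-hydroxy ketone 5 to aldehyde 6 under a dinuclear zinc catalyst (Et2Zn with the ProPhenol ligand enantiomer that gives the 2R,3S series, the chelated phenol being carried as its zinc phenoxide) should give (2R,3S)-1-[4-(tert-butyldimethylsilyloxy)-2-hydroxy-6-(3-methylbut-2-enyloxy)phenyl]-3-[4-(tert-butyldimethylsilyloxy)phenyl]-2,3-dihydroxypropan-1-one F1. Mitsunobu etherification (PPh3, DIAD) of the phenol with the benzylic hydroxyl, with inversion at that carbon, should then close the pyranone and give 9.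

Step 6. Dienone 10 may undergo a Cope shift to C8 before it enolises, which leads to the 8-(3-methylbut-2-enyl) isomer instead of the 6-(1,1-dimethylallyl) compound. The fallback moves the rearrangement to a substrate in which this path is closed by the structure; it sets out from 1 and 3 and comes back at 11.
- Mitsunobu etherification of the free 4-OH of 1 with 3 should give 1-[2,6-dihydroxy-4-(3-methylbut-2-enyloxy)phenyl]ethan-1-one F2. Both ortho positions of this ether are equivalent and the para position carries the acetyl group.
- Thermal Claisen rearrangement (N,N-diethylaniline, 180 °C) can therefore only end at 1-[2,4,6-trihydroxy-3-(2-methylbut-3-en-2-yl)phenyl]ethan-1-one F3.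
- Silylation of the only non-chelated hydroxyl should give 1-[4-(tert-butyldimethylsilyloxy)-2,6-dihydroxy-3-(2-methylbut-3-en-2-yl)phenyl]ethan-1-one F4.
- Enolate hydroxylation as in step 3, with one more equivalent of base, should give 1-[4-(tert-butyldimethylsilyloxy)-2,6-dihydroxy-3-(2-methylbut-3-en-2-yl)phenyl]-2-hydroxyethan-1-one F5.
- Acetalisation with 6 as in step 4, through the less hindered of the two chelated hydroxyls, should give 8-(tert-butyldimethylsilyloxy)-2-[4-(tert-butyldimethylsilyloxy)phenyl]-6-hydroxy-7-(2-methylbut-3-en-2-yl)-4H-1,3-benzodioxepin-5-one F6.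
- The ring contraction of step 5 applied to F6 should give 11 directly.

Step 4. The seven-membered mixed acetal may not be favoured at equilibrium, so that open or oligomeric acetals form, or it may rearrange early and without stereocontrol under the acid at 40 °C. The fallback replaces the equilibrium acetalisation by a kinetic silyl-transfer acetalisation at low temperature; it sets out from 5 and comes back at 7. Silylation of both hydroxyls (TMSCl, Et3N) should give 1-[4-(tert-butyldimethylsilyloxy)-6-(3-methylbut-2-enyloxy)-2-(trimethylsilyloxy)phenyl]-2-(trimethylsilyloxy)ethan-1-one F7. Treatment of F7 with 6 and TMSOTf (5 mol%) in CH2Cl2 at −78 °C should then give 7 irreversibly.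

**Further compounds**

F1 | step 5 | (2R,3S)-1-[4-(tert-butyldimethylsilyloxy)-2-hydroxy-6-(3-methylbut-2-enyloxy)phenyl]-3-[4-(tert-butyldimethylsilyloxy)phenyl]-2,3-dihydroxypropan-1-one | CC(C)=CCOc1cc(O[Si](C)(C)C(C)(C)C)cc(O)c1C(=O)[C@H](O)[C@H](c1ccc(O[Si](C)(C)C(C)(C)C)cc1)O
F2 | step 6 | 1-[2,6-dihydroxy-4-(3-methylbut-2-enyloxy)phenyl]ethan-1-one | CC(=O)c1c(O)cc(OCC=C(C)C)cc1O
F3 | step 6 | 1-[2,4,6-trihydroxy-3-(2-methylbut-3-en-2-yl)phenyl]ethan-1-one | CC(=O)c1c(O)cc(O)c(C(C)(C)C=C)c1O
F4 | step 6 | 1-[4-(tert-butyldimethylsilyloxy)-2,6-dihydroxy-3-(2-methylbut-3-en-2-yl)phenyl]ethan-1-one | CC(=O)c1c(O)cc(O[Si](C)(C)C(C)(C)C)c(C(C)(C)C=C)c1O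
F5 | step 6 | 1-[4-(tert-butyldimethylsilyloxy)-2,6-dihydroxy-3-(2-methylbut-3-en-2-yl)phenyl]-2-hydroxyethan-1-one | OCC(=O)c1c(O)cc(O[Si](C)(C)C(C)(C)C)c(C(C)(C)C=C)c1O
F6 | step 6 | 8-(tert-butyldimethylsilyloxy)-2-[4-(tert-butyldimethylsilyloxy)phenyl]-6-hydroxy-7-(2-methylbut-3-en-2-yl)-4H-1,3-benzodioxepin-5-one (racemic) | O=C1COC(c2ccc(O[Si](C)(C)C(C)(C)C)cc2)Oc2cc(O[Si](C)(C)C(C)(C)C)c(C(C)(C)C=C)c(O)c21
F7 | step 4 | 1-[4-(tert-butyldimethylsilyloxy)-6-(3-methylbut-2-enyloxy)-2-(trimethylsilyloxy)phenyl]-2-(trimethylsilyloxy)ethan-1-one | C[Si](C)(C)OCC(=O)c1c(O[Si](C)(C)C)cc(O[Si](C)(C)C(C)(C)C)cc1OCC=C(C)C
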